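(The readings were generated by integration with made-up constants; noise was put on by code.)

The hour is the unit for this amber flask, in which substrate gives target and other capture product and which has been followed for 30.0 h; what counts is the share of other capture product in the two.

common to all: substrate 20 mM
- amber: first nucleophile 24 mM; second nucleophile 26 mM; capture agent 20 mM; protic impurity 20 mM; the very flask that is asked about, followed so far
- flask: first nucleophile 24.0 mM; second nucleophile 26.0 mM; capture agent 20.0 mM; protic impurity 20.0 mM; time 2.5 d

- amber (time / h: other capture product / %, target / %, substrate / %): 2.50: 9, 15, 61; 8.00: 18, 23, 25; 15.0: 27, 24, 7; 20.0: 26, 24, 6; 30.0: 26, 24, 1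

(scatter of a reading: 1.5 percentage points)

* share of other capture product in other capture product plus target at 20 min
* share of other capture product in other capture product plus target at 2.5 d

- the numbers in the tables scatter by 1.5 percentage points (one standard deviation)

I reckon with two times. The amber reading of 25% substrate at 8.00 h is two halvings, so I take 4.00 h as the substrate half-life, the time in which c_substrate falls to half in a first-order decay; it reckons 7.43% at 15.0 h, where the reading is 7%. The other time is the asked 2.5 d, which is far longer, at 15.0 half-lives. That reckons 0.00305% of the substrate still there, so I commit to the last amber share, 52.0%. The early time is far shorter and lies before the first reading, and the amber share reads 37.5% at 2.50 h and 43.9% at 8.00 h, so, going by that rise, my estimate is just that the early share lies below the first of these.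

The forecast gives 30% and 52%, "With no visible drift between target and other product".

The flask gives 27.6% and 50.9%, and a run ten times as long leaves the later share unchanged.

    first nucleophile + open intermediate → target (k = 831 M⁻¹ h⁻¹)
    open intermediate + capture agent → trapped intermediate (k = 25.0 M⁻¹ h⁻¹)
    second nucleophile + open intermediate → other capture product (k = 272 M⁻¹ h⁻¹)
    second nucleophile + protic impurity → quenched reagent (k = 3.44 M⁻¹ h⁻¹)
    target ⇌ isomer of the product (K = 1.98, k = 0.510 h⁻¹)
    substrate → open intermediate (k = 0.179 h⁻¹)

At 0.250 d the half-life reckons 35.4% of the substrate in this flask, and 34.2% stands there. In the neighbour flask charged with 50 mM of substrate, the same 15.0 half-lives reckon 0.00153 mM left; its substrate stands at 0%, and its share at 69.4%.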